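## The problem

Compound 30 is a γ-lactone cis-fused to a cycloheptane, numbered here as a cyclohepta[b]furan-2-one (O1, C2, C3, C3a, C4 to C8, C8a). Its seven stereocentres are contiguous: six on the carbocycle (C5, C6, C7, C8, C8a, C3a) and C3 on the lactone. With the C3a branch taken as up, the carbocycle carries C5–OH down, C6–CH3 up, C7–OH up with the butenoyl group down, C8–O down and C8a–O up; the C3 methyl lies on the concave face of the lactone, cis to C4. C3a can come from the chiral pool; together with an allylic oxygen it can place C5 and C6, C6 can steer a nucleophile to C7, C3a and C7 can steer an oxidant to one face of a C8=C8a alkene, and the folded bicycle can steer a proton to C3. Two relationships are awkward: the C6 methyl is trans to the C5 oxygen but cis to the C3a branch, which by conformational analysis is neither the kinetic nor the thermodynamic result of protonating a 2-methyl-3-oxy ketone at C6; and the C7 carbon substituent is cis to the C8 oxygen, the face that the polar Felkin–Anh preference opposes if a C7 ketone is attacked after C8 is oxygenated. Sensitive points are the tertiary α-hydroxy enone, the isobutyrate next to a free tertiary hydroxyl (acyl shift under base), the kinetically set C3 centre, and any C7 ketone with the lactone oxygen at C8a in its β position (E1cB). The key step is possible because the C6 methyl, C5 oxygen, C4 methylene and the three-carbon branch on C3a are spaced as the C2 methyl, C3, C4 and C5 isopropenyl group of carvone, with C7 as the carbonyl carbon: only C8 is missing, and it can be inserted between C7 and C8a.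

## Retrosynthesis

**30 ⇐ 29 ⇐ 28.** The end of the route is kept free of base. The two hydroxyls are unveiled from silyl ethers (29), and the (E)-but-2-enoyl group of 29 is traced to the 3-hydroxybut-1-ynyl group of 28 by a Meyer–Schuster 1,3-transposition. No C–C bond is cut, but the acyl group becomes an alkyne that survives base, peracid and enolate chemistry. The neighbouring cut, C7–C(=O) with an acyl anion added to a ring ketone at the end, would meet the lactone, the isobutyrate, a β-acyloxy ketone and the wrong facial bias at once. The forward step must transpose only the secondary carbinol, so the tertiary C7 oxygen stays silylated.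

**28 ⇐ 27 ⇐ 25 ⇐ 23 + 24.** C3 is left uncontrolled until the bicycle exists and is then set by protonating enolate 26 on the convex face (27). The isobutyrate is put on first (25 from 23 and isobutyryl chloride 24), so that no C8 alkoxide ever sits next to the C7 silyl ether, where it could take the silyl group.

**23 ⇐ 22 ⇐ 21 ⇐ 20.** The C8a–O1 and C8–O bonds are cut together: the side-chain carboxylate of 22 opens the lower-face epoxide at C8a, giving the cis lactone and the trans C8 hydroxyl in one event. Iodolactonisation of the same alkene would fix C8a as well but leave iodine where an oxygen is needed with retention. Epoxidising an enone before the C7 addition would leave a β-acyloxy ketone. Precursor 20 has two stereocentres and one ring fewer; the forward step needs peracid attack on the lower face.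

**20 ⇐ 19 ⇐ 16 + 17.** The C7–C(sp) bond is cut: dilithium alkynide 18, made from (S)-but-3-yn-2-ol 17, adds to enone 16. At this stage C6 is the only stereocentre next to the carbonyl, C8 is sp2 and carries no oxygen, and no lactone is present. Attack from the lower face, away from the C6 methyl and the C3a branch, puts the new carbon trans to the C6 methyl. The precursor loses the quaternary centre.

**16 ⇐ 13.** The C8=C8a double bond comes from Saegusa–Ito dehydrogenation of cycloheptanone 13 through enol ether 15; kinetic deprotonation at the C8 methylene gives the regiochemistry.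

**13 ⇐ 10 + 11.** The C7–C8 and C8–C8a bonds are cut and C8 is removed, leaving cyclohexanone 10 and trimethylsilyldiazomethane 11. Against closing the seven-membered ring by cyclisation, this ring enlargement creates no stereocentre and keeps the three already set. It requires that the unsubstituted methylene, not the methyl-bearing carbon, migrates.

**10 ⇐ 9 ⇐ 8 ⇐ 7 ⇐ 4 ⇐ 2 ⇐ 1.** Cyclohexanone 10 maps on to (R)-carvone 1. The C5–O and C6–H bonds are made in one syn hydroboration of the ring alkene of cis-carveol 2, from the face opposite the allylic oxygen, which is the reliable way to get the methyl trans to the oxygen and cis to the branch. A shorter entry by epoxidation of 1 and reductive opening is expected to place the methyl cis to the hydroxyl, and protonation or equilibration at C6 should not correct this. Hydroboration also turns the isopropenyl group into the primary alcohol (4), which is needed at the acid level anyway. Oxidative lactonisation (7) then tells the C7 hydroxyl (cis to the side chain) from the C5 hydroxyl, which is silylated (8) before methanolysis (9) and oxidation give 10. The price is a C3 epimer pair, converged at 27.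

## Roads not taken

Alternative 1: The cut is through C4–C5 and C8–C8a. In the forward direction 3-methylfuran A1 would be combined with the mixed acetal A2, the triethylsilyl enol ether of 1-methoxy-1-[(S)-1-phenylethoxy]propan-2-one, under trimethylsilyl triflate. The chiral alkoxy-substituted 2-silyloxyallyl cation released from A2 would add across the 2,5-positions of the furan A1 in a (4+3) cycloaddition and give the oxygen-bridged cycloheptenone A3.
- Merits: two C–C bonds and the seven-membered ring form in one step from simple pieces, with a ketone at C3a for the side chain, an alkoxy group at C8a and the C6 methyl on an alkene.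
- Weak points: the regiochemistry with the unsymmetrical furan A1 and the facial control by the auxiliary both have to be right. One bridging oxygen serves C5 and C8, yet the target needs a separate oxygen on each, so the bridge must be cut and one position re-oxygenated. C3a and C3 must then be made from the ketone without help from the chiral pool, and C7 still has to be built from the C6=C7 alkene by addition to a ketone flanked by the C8 oxygen.
- Comparison: this road builds the ring more convergently than the chosen plan, which spends six steps before the ring enlargement. The chosen plan sets against it a C3a centre bought with carvone, one hydroboration that fixes C5 and C6, and a shorter path after the ring is in hand.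

Alternative 2: The cut is the C3a–C8a bond. The open-chain aldehyde A4, which carries the C8a formyl group at one end and a (Z)-2-(bromomethyl)enoate at the other, would be closed with CrCl2 (divalent chromium). The γ-carbon of the allylchromium species adds to the C8a aldehyde and the hydroxy ester lactonises to the α-methylene lactone A5, with the C7/C8 diol held as an acetonide.
- Merits: the trans C7/C8 diol, the quaternary C7 and C5/C6 are set on an acyclic chain by reliable methods before the ring exists. The methylene lactone gives C3 by hydrogen delivery to the convex face without carrying epimers.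
- Weak points: a long linear chain with four stereocentres is needed first. A seven-membered ring must close in a chromium-mediated allylation whose selectivity at the two new centres relative to C8 is not secured. The C7 oxymethyl group still needs three or more steps to become the butenoyl ketone.
- Comparison: for C7, C8 and C3 this road is better controlled than the chosen plan, which stakes C7 on a substrate-controlled addition and C8 on a facial preference. The chosen plan sets against it a much shorter access to the carbocycle and no medium-ring closure.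

Alternative 3: The cut is C3–C3a. The C8a diazoacetate A6 would be decomposed by a chiral dirhodium tetracarboxamidate such as Rh2(4S-MACIM)4, and the carbenoid would insert into the cis C3a–H bond to close the lactone A7, which lacks only the C3 methyl.
- Merits: the cis ring fusion follows from geometry, the lactone appears in one late step, and no side chain has to be carried.
- Weak points: the fully substituted cycloheptane must come from elsewhere, without a chiral-pool C3a. Site selectivity among several C–H bonds rests on the catalyst. Methylating the lactone enolate puts the methyl on the convex face, so a deprotonation–protonation is needed as well. The C7 ketone is unmasked only at the end, where the acyl unit must add cis to the C8 acyloxy group in the presence of a lactone, an ester and a β-leaving group.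
- Comparison: lactone formation is shorter and cleaner here than in the chosen plan. The chosen plan sets against it that the C7 addition is done at the enone stage, where it is chemoselective and no C8 oxygen opposes it.

Key step: step 7

Remark 1 (convention): positions in all intermediates carry the numbers of the target lactone (O1, C2, C3, C3a, C4–C8, C8a); "upper face" is the face of the C3a side chain.
Remark 2 (assumption): hydroboration of the isopropenyl group is taken to be unselective, so compounds 3–10, 12–16, 19–23 and 25 are pairs of C3 epimers (their SMILES leave C3 open); the pair converges in step 14.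
Remark 3 (assumption): the carbinol centre of 17 is destroyed in step 16; the (S)-enantiomer is used only so that each intermediate is one diastereomer.

## Route

Step 1
Reactants: 1 (R)-carvone
Product: 2 (1R,5R)-cis-carveol
Conditions: NaBH4, CeCl3·7H2O, MeOH, −78 → 0 °C
Reagents that add atoms: none
Why: Luche 1,2-reduction of the enone; hydride addition to carvone is known to give mainly the cis allylic alcohol (hydroxyl and isopropenyl both pseudo-equatorial). The carbinol centre is temporary but directs steps 2 and 3.

Step 2
Reactants: 2 (1R,5R)-cis-carveol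
Product: 4 5-(1-hydroxypropan-2-yl)-2-methylcyclohexane-1,3-diol (C5 hydroxyl trans to the side chain; C3 epimers), via tris-borane adduct 3 (not isolated)
Conditions: BH3·THF (excess), THF, 0 °C → rt; then NaOH, H2O2, H2O, 0 °C → rt
Reagents that add atoms: hydrogen peroxide, OO
Why: Hydroboration–oxidation; syn addition of H (to C6) and B (to C5) to the trisubstituted alkene from the face opposite the allylic C7 oxygen and the C3a branch makes C5–O lower-face and C6–CH3 upper-face, trans to each other by mechanism. The isopropenyl group gives the primary alcohol without control at C3, and oxidation proceeds with retention.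

Step 3
Reactants: 4 5-(1-hydroxypropan-2-yl)-2-methylcyclohexane-1,3-diol
Product: 7 7-hydroxy-4,8-dimethyl-2-oxabicyclo[3.3.1]nonan-3-one (bridged lactone on the C7 oxygen; C5 hydroxyl free), via hydroxy aldehyde 5 (not isolated), via lactol 6 (not isolated)
Conditions: TEMPO (cat.), PhI(OAc)2 (2.5 equiv), CH2Cl2, rt
Reagents that add atoms: none
Why: Oxoammonium oxidation with oxidative lactonisation of a 1,5-diol; the primary alcohol is oxidised first, the aldehyde can form a lactol only with the C7 hydroxyl, which is cis-1,3 to the side chain, and the lactol is oxidised on. The trans C5 hydroxyl cannot bridge and stays free, which tells the two secondary alcohols apart.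

Step 4
Reactants: 7 7-hydroxy-4,8-dimethyl-2-oxabicyclo[3.3.1]nonan-3-one
Product: 8 7-(tert-butyldimethylsilyloxy)-4,8-dimethyl-2-oxabicyclo[3.3.1]nonan-3-one
Conditions: Me2(t-Bu)SiCl, imidazole, DMF, rt
Reagents that add atoms: tert-butyldimethylsilyl chloride, CC(C)(C)[Si](C)(C)Cl
Why: Standard silylation of the only free (equatorial secondary) hydroxyl; this ether stays until the last step.

Step 5
Reactants: 8 7-(tert-butyldimethylsilyloxy)-4,8-dimethyl-2-oxabicyclo[3.3.1]nonan-3-one
Product: 9 methyl 2-[3-(tert-butyldimethylsilyloxy)-5-hydroxy-4-methylcyclohexyl]propanoate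
Conditions: K2CO3 (cat.), MeOH, rt
Reagents that add atoms: methanol, CO
Why: Base-catalysed transesterification; the bridged δ-lactone, which holds both bridging groups axial, opens in methanol to the methyl ester and frees only the C7 hydroxyl.

Step 6
Reactants: 9 methyl 2-[3-(tert-butyldimethylsilyloxy)-5-hydroxy-4-methylcyclohexyl]propanoate
Product: 10 methyl 2-[(1R,3R,4S)-3-(tert-butyldimethylsilyloxy)-4-methyl-5-oxocyclohexyl]propanoate
Conditions: Dess–Martin periodinane, NaHCO3, CH2Cl2, 0 °C → rt
Reagents that add atoms: none
Why: Dess–Martin oxidation under buffered, non-enolising conditions; the C6 centre (methyl trans to the silyloxy group) is not the thermodynamically preferred epimer and is therefore never exposed to equilibrating base from here to step 9.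

Step 7
Reactants: 10 methyl 2-[(1R,3R,4S)-3-(tert-butyldimethylsilyloxy)-4-methyl-5-oxocyclohexyl]propanoate; 11 trimethylsilyldiazomethane
Product: 13 methyl 2-[(1S,3R,4S)-3-(tert-butyldimethylsilyloxy)-4-methyl-5-oxocycloheptyl]propanoate, via α-trimethylsilyl ketone 12 (not isolated)
Conditions: AlMe3, CH2Cl2, −78 → −40 °C; then 1 M HCl, THF, 0 °C
Reagents that add atoms: none
Why: AlMe3 binds the ketone oxygen of 10 and the nucleophilic carbon of 11 adds to C7, giving a β-aluminoxy diazonium species. Loss of N2 is concerted with a 1,2-shift of the C8a methylene from C7 to the diazo carbon, which becomes C8: the C7–C8 and C8–C8a bonds form and the old C7–C8a bond breaks, so the seven-membered ring arises by ring enlargement and not by an exo or endo cyclisation. The first product is the 2-trimethylsilyl ketone 12, and protodesilylation on acidic work-up gives 13. The closest known reaction type is the Lewis acid promoted Tiffeneau–Demjanov-type homologation of 2-substituted cyclohexanones with trimethylsilyldiazomethane. No stereocentre is kept from this step (the silyl-bearing C8 becomes CH2), and C3a, C5 and C6 are spectators. The selectivity needed is migration of the C8a methylene and not of the C6 methine; it is secured by the lower substitution of C8a, by the bulk of the silyl group on the carbon that receives the migrating group, and by the electron-withdrawing β-silyloxy group on the C6 side. Low temperature and the absence of base protect the C6 centre, and the ester reacts with neither reagent.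

Step 8
Reactants: 13 methyl 2-[(1S,3R,4S)-3-(tert-butyldimethylsilyloxy)-4-methyl-5-oxocycloheptyl]propanoate
Product: 16 methyl 2-[(1R,5S,6R)-6-(tert-butyldimethylsilyloxy)-5-methyl-4-oxocyclohept-2-en-1-yl]propanoate, via lithium enolate 14 (not isolated), via trimethylsilyl enol ether 15 (not isolated)
Conditions: LiN(iPr)2, Me3SiCl, THF, −78 °C; then Pd(OAc)2, MeCN, rt
Reagents that add atoms: none
Why: Kinetic deprotonation at the unhindered C8 methylene (the ketone is far more acidic than the ester) with internal silyl quench, then Saegusa–Ito oxidation: the palladium enolate loses the C8a hydrogen by β-hydride elimination to give the C8=C8a enone. C6 is not enolised.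

Step 9
Reactants: 16 methyl 2-[(1R,5S,6R)-6-(tert-butyldimethylsilyloxy)-5-methyl-4-oxocyclohept-2-en-1-yl]propanoate; 17 (S)-but-3-yn-2-ol
Product: 19 C7 tertiary alcohol carrying the (S)-3-hydroxybut-1-ynyl group on the lower face (C7 hydroxyl up), via dilithium alkynide 18 (not isolated)
Conditions: 17, n-BuLi (2 equiv per 17), THF, −78 → 0 °C; then 16, −78 °C; aq. NH4Cl
Reagents that add atoms: none
Why: 1,2-Addition of a lithium acetylide to an enone; acetylides are weak bases, so C6–H and the ester are left alone at −78 °C. Control comes from C6 in the Felkin–Anh sense: with the ring bond C6–C5 roughly perpendicular to the carbonyl plane the nucleophile enters anti to it and past C6–H, away from the C6 methyl and the C3a branch, which puts the alkynyl group on the lower face (trans to the C6 methyl) and the hydroxyl on the upper face.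

Step 10
Reactants: 19 C7 tertiary alcohol carrying the (S)-3-hydroxybut-1-ynyl group
Product: 20 bis(triethylsilyl) ether of 19 (C7–O and side-chain O silylated)
Conditions: Et3SiOTf, 2,6-lutidine, CH2Cl2, −78 → 0 °C
Reagents that add atoms: triethylsilyl trifluoromethanesulfonate, CC[Si](CC)(CC)OS(=O)(=O)C(F)(F)F
Why: Silyl triflate silylation of both the secondary and the hindered tertiary hydroxyl; capping the C7 hydroxyl removes its syn-directing effect on the peracid in step 11 and later keeps it out of the gold chemistry.

Step 11
Reactants: 20 bis(triethylsilyl) ether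
Product: 21 C8–C8a epoxide on the lower face
Conditions: mCPBA, NaHCO3, CH2Cl2, 0 °C → rt
Reagents that add atoms: 3-chloroperoxybenzoic acid, OOC(=O)c1cccc(Cl)c1
Why: Prilezhaev epoxidation of the only alkene (the internal alkyne is far slower); the upper face is screened at both allylic carbons, by the C7 silyloxy group and the C3a side chain, so oxygen should be delivered to the lower face.

Step 12
Reactants: 21 C8–C8a epoxide on the lower face
Product: 23 cis-fused γ-lactone carrying the lower-face C8 hydroxyl (C3 epimers), via epoxy acid 22 (not isolated)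
Conditions: LiOH, THF/H2O, rt; then AcOH to pH 4, rt → 40 °C
Reagents that add atoms: lithium hydroxide, [Li+].[OH-]
Why: Saponification frees the carboxyl group on the upper face; on mild acidification it opens the epoxide by 5-exo SN2 attack at C8a with inversion (O1 up, cis ring fusion), and the epoxide oxygen stays on C8 as the lower-face hydroxyl. Attack at C8 would be 6-endo at a neopentyl carbon.

Step 13
Reactants: 23 cis-fused γ-lactone carrying the lower-face C8 hydroxyl; 24 isobutyryl chloride
Product: 25 C8 isobutyrate (C3 epimers)
Conditions: pyridine, DMAP (cat.), CH2Cl2, 0 °C → rt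
Reagents that add atoms: none
Why: DMAP-catalysed acylation of the only free hydroxyl; it is done before any enolate chemistry so that no C8 alkoxide can take the silyl group from the neighbouring C7 oxygen.

Step 14
Reactants: 25 C8 isobutyrate (C3 epimers)
Product: 27 (3R)-lactone with the C3 methyl on the concave face, via lithium enolate 26 (not isolated)
Conditions: LiN(iPr)2, THF, −78 °C; then 2,6-di-tert-butylphenol, −78 °C
Reagents that add atoms: none
Why: Enolisation and kinetic protonation of a cis-fused lactone; both C3 epimers give the same planar enolate 26, and the bulky phenol protonates it on the convex face (the face of H3a and H8a), which leaves the methyl on the concave face, cis to C4, as in the target. An enolate formed at the isobutyrate is returned unchanged because its α-carbon is not stereogenic.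

Step 15
Reactants: 27 (3R)-lactone
Product: 28 secondary propargylic alcohol (C7 triethylsilyl and C5 tert-butyldimethylsilyl ethers kept)
Conditions: PPTS, MeOH/CH2Cl2, 0 °C
Reagents that add atoms: none
Why: Acid-catalysed methanolysis removes the unhindered secondary triethylsilyl ether much faster than the neopentyl-like tertiary one or the tert-butyldimethylsilyl ether.

Step 16
Reactants: 28 secondary propargylic alcohol
Product: 29 C7 (E)-but-2-enoyl ketone (C7 triethylsilyl and C5 tert-butyldimethylsilyl ethers)
Conditions: Ph3PAuNTf2 (cat.), MeOH (1 equiv), toluene, rt → 50 °C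
Reagents that add atoms: none
Why: Gold-catalysed Meyer–Schuster rearrangement of a secondary propargylic alcohol; monovalent gold activates the alkyne, the oxygen is transposed from the carbinol carbon to the alkyne carbon attached to C7, and the allenol tautomerises to the conjugated ketone with the (E)-alkene as the stable geometry. The tertiary oxygen is kept silylated so that it neither ionises readily nor cyclises on to the activated alkyne.

Step 17
Reactants: 29 C7 (E)-but-2-enoyl ketone
Product: 30 (3R,3aS,5R,6S,7S,8S,8aR)-7-[(E)-but-2-enoyl]-5,7-dihydroxy-3,6-dimethyl-2-oxooctahydro-2H-cyclohepta[b]furan-8-yl 2-methylpropanoate (CNP0268641.1)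
Conditions: HF·pyridine, pyridine/THF, 0 °C → rt
Reagents that add atoms: none
Why: Fluoride cleavage of both silyl ethers under weakly acidic conditions, which avoids base-induced acyl shift from O8 to O7, C3 epimerisation and retro-aldol cleavage of the α-hydroxy ketone.

## Compound list

1 | (R)-carvone, (5R)-2-methyl-5-(prop-1-en-2-yl)cyclohex-2-en-1-one | CC1=CC[C@H](CC1=O)C(C)=C | starting material
2 | (1R,5R)-cis-carveol (hydroxyl cis to isopropenyl) | O[C@H]1C(C)=CC[C@@H](C(C)=C)C1 | intermediate
3 | tris-borane adduct of 2, drawn as monomer: O-boryl at C7, BH2 at C5 (lower face) and at the side-chain CH2; C3 epimers | [BH2]O[C@H]1[C@@H](C)[C@H]([BH2])C[C@@H](C(C)C[BH2])C1 | intermediate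
4 | 5-(1-hydroxypropan-2-yl)-2-methylcyclohexane-1,3-diol: 1-OH (C7) cis to the methyl and to the side chain, 3-OH (C5) trans to both; C3 epimers | O[C@H]1[C@@H](C)[C@H](O)C[C@@H](C(C)CO)C1 | intermediate
5 | 2-(3,5-dihydroxy-4-methylcyclohexyl)propanal, ring configuration as in 4; C3 epimers | O[C@H]1[C@@H](C)[C@H](O)C[C@@H](C(C)C=O)C1 | intermediate
6 | 3,7-dihydroxy-4,8-dimethyl-2-oxabicyclo[3.3.1]nonane (lactol on the C7 oxygen); C2 and C3 epimers | OC1O[C@H]2[C@@H](C)[C@H](O)C[C@@H](C1C)C2 | intermediate
7 | 7-hydroxy-4,8-dimethyl-2-oxabicyclo[3.3.1]nonan-3-one (7-OH = C5–OH, trans to the lactone bridge; 8-methyl cis to the bridge); C3 epimers | O=C1O[C@H]2[C@@H](C)[C@H](O)C[C@@H](C1C)C2 | intermediate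
8 | 7-(tert-butyldimethylsilyloxy)-4,8-dimethyl-2-oxabicyclo[3.3.1]nonan-3-one; C3 epimers | O=C1O[C@H]2[C@@H](C)[C@H](O[Si](C)(C)C(C)(C)C)C[C@@H](C1C)C2 | intermediate
9 | methyl 2-[3-(tert-butyldimethylsilyloxy)-5-hydroxy-4-methylcyclohexyl]propanoate (5-OH cis to side chain and methyl; silyloxy trans to both); C3 epimers | O[C@H]1[C@@H](C)[C@H](O[Si](C)(C)C(C)(C)C)C[C@@H](C(C)C(=O)OC)C1 | intermediate
10 | methyl 2-[(1R,3R,4S)-3-(tert-butyldimethylsilyloxy)-4-methyl-5-oxocyclohexyl]propanoate (silyloxy trans to side chain, methyl trans to silyloxy); C3 epimers | O=C1[C@@H](C)[C@H](O[Si](C)(C)C(C)(C)C)C[C@@H](C(C)C(=O)OC)C1 | intermediate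
11 | trimethylsilyldiazomethane | C[Si](C)(C)C=[N+]=[N-] | starting material
12 | methyl 2-[3-(tert-butyldimethylsilyloxy)-4-methyl-5-oxo-6-(trimethylsilyl)cycloheptyl]propanoate (silyl on C8, either configuration); C3 epimers | O=C1[C@@H](C)[C@H](O[Si](C)(C)C(C)(C)C)C[C@@H](C(C)C(=O)OC)CC1[Si](C)(C)C | intermediate
13 | methyl 2-[(1S,3R,4S)-3-(tert-butyldimethylsilyloxy)-4-methyl-5-oxocycloheptyl]propanoate (ketone carbon = C7); C3 epimers | O=C1[C@@H](C)[C@H](O[Si](C)(C)C(C)(C)C)C[C@@H](C(C)C(=O)OC)CC1 | intermediate
14 | lithium C7(O)=C8 enolate of 13 | [Li]OC=1[C@@H](C)[C@H](O[Si](C)(C)C(C)(C)C)C[C@@H](C(C)C(=O)OC)CC=1 | intermediate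
15 | trimethylsilyl enol ether of 13 (C7=C8) | C[Si](C)(C)OC=1[C@@H](C)[C@H](O[Si](C)(C)C(C)(C)C)C[C@@H](C(C)C(=O)OC)CC=1 | intermediate
16 | methyl 2-[(1R,5S,6R)-6-(tert-butyldimethylsilyloxy)-5-methyl-4-oxocyclohept-2-en-1-yl]propanoate (C7 ketone, C8=C8a); C3 epimers | O=C1[C@@H](C)[C@H](O[Si](C)(C)C(C)(C)C)C[C@@H](C(C)C(=O)OC)C=C1 | intermediate
17 | (S)-but-3-yn-2-ol | C[C@H](O)C#C | starting material
18 | dilithium salt of 17 (O-lithio, C-lithio) | C[C@H](O[Li])C#C[Li] | intermediate
19 | methyl 2-[6-(tert-butyldimethylsilyloxy)-4-hydroxy-4-[(S)-3-hydroxybut-1-ynyl]-5-methylcyclohept-2-en-1-yl]propanoate: C7–OH upper face, alkynyl lower face; C3 epimers | C[C@H](O)C#C[C@]1(O)[C@@H](C)[C@H](O[Si](C)(C)C(C)(C)C)C[C@@H](C(C)C(=O)OC)C=C1 | intermediate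
20 | bis(triethylsilyl) ether of 19 (C7–O and butynyl O); C3 epimers | C[C@H](O[Si](CC)(CC)CC)C#C[C@]1(O[Si](CC)(CC)CC)[C@@H](C)[C@H](O[Si](C)(C)C(C)(C)C)C[C@@H](C(C)C(=O)OC)C=C1 | intermediate
21 | C8–C8a epoxide of 20, oxygen on the lower face (trans to the C3a side chain and the C7 silyloxy group); C3 epimers | C[C@H](O[Si](CC)(CC)CC)C#C[C@]1(O[Si](CC)(CC)CC)[C@@H](C)[C@H](O[Si](C)(C)C(C)(C)C)C[C@@H](C(C)C(=O)OC)[C@@H]2O[C@H]12 | intermediate
22 | carboxylic acid of 21 (epoxy acid); C3 epimers | C[C@H](O[Si](CC)(CC)CC)C#C[C@]1(O[Si](CC)(CC)CC)[C@@H](C)[C@H](O[Si](C)(C)C(C)(C)C)C[C@@H](C(C)C(O)=O)[C@@H]2O[C@H]12 | intermediate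
23 | cis-fused lactone: O1 on C8a upper face, C8–OH lower face, C7 triethylsilyloxy up and silyloxybutynyl down, C6 methyl up, C5 tert-butyldimethylsilyloxy down; C3 epimers | C[C@H](O[Si](CC)(CC)CC)C#C[C@]1(O[Si](CC)(CC)CC)[C@@H](C)[C@H](O[Si](C)(C)C(C)(C)C)C[C@@H]2[C@@H](OC(=O)C2C)[C@@H]1O | intermediate
24 | isobutyryl chloride (2-methylpropanoyl chloride) | CC(C)C(Cl)=O | starting material
25 | C8 isobutyrate of 23; C3 epimers | C[C@H](O[Si](CC)(CC)CC)C#C[C@]1(O[Si](CC)(CC)CC)[C@@H](C)[C@H](O[Si](C)(C)C(C)(C)C)C[C@@H]2[C@@H](OC(=O)C2C)[C@@H]1OC(=O)C(C)C | intermediate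
26 | lithium enolate of lactone 25 (C2(OLi)=C3) | C[C@H](O[Si](CC)(CC)CC)C#C[C@]1(O[Si](CC)(CC)CC)[C@@H](C)[C@H](O[Si](C)(C)C(C)(C)C)C[C@@H]2[C@@H](OC(O[Li])=C2C)[C@@H]1OC(=O)C(C)C | intermediate
27 | (3R)-epimer of 25: C3 methyl on the concave face, cis to C4 | C[C@H](O[Si](CC)(CC)CC)C#C[C@]1(O[Si](CC)(CC)CC)[C@@H](C)[C@H](O[Si](C)(C)C(C)(C)C)C[C@@H]2[C@@H](OC(=O)[C@@H]2C)[C@@H]1OC(=O)C(C)C | intermediate
28 | 27 with the butynyl hydroxyl free (C7 triethylsilyl ether and C5 tert-butyldimethylsilyl ether kept) | C[C@H](O)C#C[C@]1(O[Si](CC)(CC)CC)[C@@H](C)[C@H](O[Si](C)(C)C(C)(C)C)C[C@@H]2[C@@H](OC(=O)[C@@H]2C)[C@@H]1OC(=O)C(C)C | intermediate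
29 | 7-O-triethylsilyl 5-O-tert-butyldimethylsilyl ether of the target: (E)-but-2-enoyl on C7 lower face | C/C=C/C(=O)[C@]1(O[Si](CC)(CC)CC)[C@@H](C)[C@H](O[Si](C)(C)C(C)(C)C)C[C@@H]2[C@@H](OC(=O)[C@@H]2C)[C@@H]1OC(=O)C(C)C | intermediate
30 | (3R,3aS,5R,6S,7S,8S,8aR)-7-[(E)-but-2-enoyl]-5,7-dihydroxy-3,6-dimethyl-2-oxooctahydro-2H-cyclohepta[b]furan-8-yl 2-methylpropanoate | C/C=C/C(=O)[C@]1(O)[C@@H](C)[C@H](O)C[C@@H]2[C@@H](OC(=O)[C@@H]2C)[C@@H]1OC(=O)C(C)C | target

## Step count and risks

Total: 17 steps, all in one line from 1; the longest linear sequence is 17 steps. Compounds 11, 17 and 24 are bought.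

**Step 7 (key step).** What may go wrong: partial migration of the methyl-bearing C6 instead of C8a, a second homologation of the product ketone, epoxide formation in place of the shift, or Lewis acid induced epimerisation at C6 and β-elimination of the C5 silyloxy group. Fallback: form the same two bonds by cyclopropanation instead of diazo insertion. From 10, kinetic silylation (LiN(iPr)2, Me3SiCl) gives the six-membered trimethylsilyl enol ether F1. Et2Zn/CH2I2 gives the 1-silyloxybicyclo[4.1.0]heptane F2. FeCl3 in DMF opens the internal cyclopropane bond to the 3-chlorocycloheptanone F3. NaOAc in MeOH then eliminates HCl, and the route is rejoined at enone 16 (13 and step 8 are bypassed).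

**Step 9.** What may go wrong: poor or reversed facial selectivity of a small, rod-like nucleophile at C7 (entry on the upper face over the ring, as small nucleophiles prefer with 2-alkylcyclohexanones), or enolisation towards C6 with loss of the C6 configuration. Fallback: let the C5 oxygen deliver the nucleophile. From 16, HF·pyridine gives the C5 hydroxy enone F4. Separately, 17 is silylated (Et3SiCl, imidazole) to (S)-(but-3-yn-2-yloxy)triethylsilane F5, and EtMgBr converts this into the bromomagnesium alkynide F6. The reagent is used in excess, so that the C5 magnesium alkoxide on the lower face holds it and passes the alkynyl group to the same face; this gives the C5,C7-diol F7. Me2(t-Bu)SiCl/imidazole silylates only the secondary C5 hydroxyl and gives the silyl ether F8, and Et3SiOTf then gives 20.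

**Step 11.** What may go wrong: peracid attack on the upper face, which gives an epoxide that the side-chain acid cannot open, or slow reaction at a hindered alkene. Fallback: fix C8a by iodolactonisation and bring in the C8 oxygen by radical trapping. From 20, LiOH gives the carboxylic acid F9. I2/NaHCO3 in MeCN gives the iodolactone F10; only a lower-face iodonium ion can be captured by the upper-face carboxylate, so O1 is up and iodine is down whatever the facial bias. Bu3SnH with excess TEMPO replaces iodine by the aminoxyl group on the convex lower face and gives the alkoxyamine F11. Zn/AcOH cleaves the N–O bond and gives 23.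

**Step 14.** What may go wrong: slow deprotonation of the epimer whose C3–H points into the concave face, or poor face selectivity of the protonation, which leaves the convex-face methyl epimer. Fallback: deliver the C3 hydrogen as an atom. From 25, enolate 26 is trapped with PhSeCl on the convex face to give the C3 phenylselanyl lactone F12, which forces the methyl to the concave face. Bu3SnH/AIBN then cleaves the C–Se bond, and the planar C3 radical takes hydrogen from the bulky stannane on the convex face, giving 27.

**Step 16.** What may go wrong: slow oxygen transfer to the alkyne carbon next to the quaternary C7, hydration with the wrong regiochemistry, or loss of the tertiary silyl ether followed by cyclisation of the free hydroxyl on to the activated alkyne. Fallback: change the migrating group from hydroxyl to acetate. From 28, Ac2O/pyridine/DMAP gives the propargylic acetate F13. Ph3PAuNTf2 in wet butanone brings about the 3,3-acyloxy shift to the allenyl acetate F14, whose hydrolysis in the same flask gives 29.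

## Further compounds

F1 | step 7 | trimethylsilyl enol ether of 10 (C7=C8a, six-membered ring) | C[Si](C)(C)OC=1[C@@H](C)[C@H](O[Si](C)(C)C(C)(C)C)C[C@@H](C(C)C(=O)OC)C=1
F2 | step 7 | 1-(trimethylsilyloxy)bicyclo[4.1.0]heptane from F1 (cyclopropane CH2 = C8) | C[Si](C)(C)OC12[C@@H](C)[C@H](O[Si](C)(C)C(C)(C)C)C[C@@H](C(C)C(=O)OC)C1C2
F3 | step 7 | 3-chlorocycloheptanone (chlorine on C8a, ketone at C7) | O=C1[C@@H](C)[C@H](O[Si](C)(C)C(C)(C)C)C[C@@H](C(C)C(=O)OC)C(Cl)C1
F4 | step 9 | C5 hydroxy enone (16 without the silyl group) | O=C1[C@@H](C)[C@H](O)C[C@@H](C(C)C(=O)OC)C=C1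
F5 | step 9 | (S)-(but-3-yn-2-yloxy)triethylsilane | C[C@H](O[Si](CC)(CC)CC)C#C
F6 | step 9 | bromomagnesium alkynide of F5 | C[C@H](O[Si](CC)(CC)CC)C#C[Mg]Br
F7 | step 9 | C5,C7-diol carrying the triethylsilyloxybutynyl group on the C7 lower face | C[C@H](O[Si](CC)(CC)CC)C#C[C@]1(O)[C@@H](C)[C@H](O)C[C@@H](C(C)C(=O)OC)C=C1
F8 | step 9 | C5 tert-butyldimethylsilyl ether of F7 (C7 hydroxyl free) | C[C@H](O[Si](CC)(CC)CC)C#C[C@]1(O)[C@@H](C)[C@H](O[Si](C)(C)C(C)(C)C)C[C@@H](C(C)C(=O)OC)C=C1
F9 | step 11 | carboxylic acid of 20 | C[C@H](O[Si](CC)(CC)CC)C#C[C@]1(O[Si](CC)(CC)CC)[C@@H](C)[C@H](O[Si](C)(C)C(C)(C)C)C[C@@H](C(C)C(O)=O)C=C1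
F10 | step 11 | iodolactone: O1 on C8a upper face, iodine on C8 lower face | C[C@H](O[Si](CC)(CC)CC)C#C[C@]1(O[Si](CC)(CC)CC)[C@@H](C)[C@H](O[Si](C)(C)C(C)(C)C)C[C@@H]2[C@@H](OC(=O)C2C)[C@@H]1I
F11 | step 11 | C8 O-(2,2,6,6-tetramethylpiperidin-1-yl) ether of 23 | C[C@H](O[Si](CC)(CC)CC)C#C[C@]1(O[Si](CC)(CC)CC)[C@@H](C)[C@H](O[Si](C)(C)C(C)(C)C)C[C@@H]2[C@@H](OC(=O)C2C)[C@@H]1ON3C(C)(C)CCCC3(C)C
F12 | step 14 | C3 phenylselanyl lactone (selenium on the convex face, methyl on the concave face) | C[C@H](O[Si](CC)(CC)CC)C#C[C@]1(O[Si](CC)(CC)CC)[C@@H](C)[C@H](O[Si](C)(C)C(C)(C)C)C[C@@H]2[C@@H](OC(=O)[C@@]2(C)[Se]c3ccccc3)[C@@H]1OC(=O)C(C)C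
F13 | step 16 | propargylic acetate of 28 | C[C@H](OC(C)=O)C#C[C@]1(O[Si](CC)(CC)CC)[C@@H](C)[C@H](O[Si](C)(C)C(C)(C)C)C[C@@H]2[C@@H](OC(=O)[C@@H]2C)[C@@H]1OC(=O)C(C)C
F14 | step 16 | allenyl acetate from F13 (1-acetoxybuta-1,2-dienyl group on C7, allene configuration open) | CC=C=C(OC(C)=O)[C@]1(O[Si](CC)(CC)CC)[C@@H](C)[C@H](O[Si](C)(C)C(C)(C)C)C[C@@H]2[C@@H](OC(=O)[C@@H]2C)[C@@H]1OC(=O)C(C)C
A1 | alternative 1 | 3-methylfuran | Cc1ccoc1
A2 | alternative 1 | triethylsilyl enol ether of 1-methoxy-1-[(S)-1-phenylethoxy]propan-2-one (mixed acetal, acetal carbon open) | C=C(O[Si](CC)(CC)CC)C(OC)O[C@@H](C)c1ccccc1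
A3 | alternative 1 | 6-methyl-2-[(S)-1-phenylethoxy]-8-oxabicyclo[3.2.1]oct-6-en-3-one | C1=C(C)[C@H]2CC(=O)[C@@H](O[C@@H](C)c3ccccc3)[C@@H]1O2
A4 | alternative 2 | open-chain C8a aldehyde with a methyl (Z)-2-(bromomethyl)enoate terminus (C7/C8 acetonide, C7 (4-methoxybenzyloxy)methyl, C5 triisopropylsilyl ether) | O=C[C@@H]1OC(C)(C)O[C@@]1(COCc2ccc(OC)cc2)[C@@H](C)[C@H](O[Si](C(C)C)(C(C)C)C(C)C)C/C=C(\CBr)C(=O)OC
A5 | alternative 2 | cis-fused α-methylene-γ-butyrolactone on the cycloheptane, C7/C8 acetonide, C7 (4-methoxybenzyloxy)methyl, C5 triisopropylsilyl ether | C(OCc4ccc(OC)cc4)[C@]1(OC(C)(C)O2)[C@@H](C)[C@H](O[Si](C(C)C)(C(C)C)C(C)C)C[C@@H]3[C@@H](OC(=O)C3=C)[C@@H]12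
A6 | alternative 3 | C8a diazoacetate of the C7 dioxolane-protected cycloheptane (C8 isobutyrate, C5 silyl ether) | O1CCOC12[C@@H](C)[C@H](O[Si](C)(C)C(C)(C)C)CC[C@@H](OC(=O)C=[N+]=[N-])[C@@H]2OC(=O)C(C)C
A7 | alternative 3 | cis-fused γ-lactone lacking the C3 methyl (C7 dioxolane, C8 isobutyrate, C5 silyl ether) | O1CCOC12[C@@H](C)[C@H](O[Si](C)(C)C(C)(C)C)C[C@@H]3[C@@H](OC(=O)C3)[C@@H]2OC(=O)C(C)C
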